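**Plan** (germacrane numbering: ring A = ten-membered carbocycle C1–C10; ring B = lactone O–C6–C7–C11–C12; C13 = exocyclic CH2; C14 on C10; C15 on C4)

1. Retrosynthesis: both oxiranes (C1–C10, C4–C5) and the angelate are removed first, giving the (1(10)E,4Z)-8-hydroxy-2-silyloxy trienolide 24; ring A is then cut at C7–C8; the open chain is cut at C6–C7 (alkynylation) and C2–C3 (vinylogous aldol).
2. Enabling feature: C13=C11–C7–C8–O is a homoallylic alcohol whose allyl part (C13, C11, C7) lies in ring B. A 3-(bromomethyl)butenolide adding through C7 to a C8 aldehyde therefore closes ring A and regenerates the exocyclic methylene in one event.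
3. Forward order: C8→C1 chain by carboalumination; C2, C3 and the 4Z alkene by a vinylogous aldol that delivers a temporary δ-lactone (opened again in step 5); C6 by alkynylation; ring B by carbonylative lactonisation (step 10); ring A last (step 15); then angelate and two epoxidations.
4. Stereochemistry: C2 from the Cu/Tol-BINAP catalyst and C6 from the Zn/ProPhenol catalyst; C7 and C8 are relayed from C6 in the key step; C1/C10 and C4/C5 are relayed from the C2 hydroxyl.

Key step: step 15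

Remark on the chemistry: the two oxiranes are treated as the oxidation state of the ring alkenes and are introduced after the bicyclic carbon skeleton (rings A and B) is complete; the facial sense of the two ligand-controlled additions (steps 4 and 8) is assigned by analogy, and the ligand antipode would be used if the first run shows the opposite sense.

**Step 1**
Reactants: 1 tert-butyl(but-3-yn-1-yloxy)dimethylsilane
Product: 3 tert-butyl{[(3E)-4-iodo-3-methylbut-3-en-1-yl]oxy}dimethylsilane, via alkenyl(dimethyl)alane 2 (not isolated)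
Conditions: Me3Al, Cp2ZrCl2 (25 mol %), CH2Cl2, 0 °C to rt; then I2, THF, −30 °C
Reagents that add atoms: trimethylaluminium C[Al](C)C; iodine II
Why: Zirconium-catalysed Negishi carboalumination adds methyl and aluminium syn across the terminal alkyne with methyl on the inner carbon, and iodinolysis of the C–Al bond with retention fixes the E geometry of the future C1=C10 bond.

**Step 2**
Reactants: 3 tert-butyl{[(3E)-4-iodo-3-methylbut-3-en-1-yl]oxy}dimethylsilane
Product: 5 (2E)-5-{[tert-butyl(dimethyl)silyl]oxy}-3-methylpent-2-enal, via alkenyllithium 4 (not isolated)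
Conditions: t-BuLi (2.1 equiv), Et2O, −78 °C; then DMF, −78 to 0 °C
Reagents that add atoms: N,N-dimethylformamide CN(C)C=O
Why: Iodine–lithium exchange goes with retention of alkene geometry, and formylation of the alkenyllithium with DMF (Bouveault-type) should give the E enal.

**Step 3**
Reactants: 6 methyl 3-methylbut-2-enoate
Product: 8 [(1-methoxy-3-methylbuta-1,3-dien-1-yl)oxy]trimethylsilane, via lithium dienolate 7 (not isolated)
Conditions: LiN(iPr)2, THF, −78 °C; then Me3SiCl, −78 °C to rt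
Reagents that add atoms: chlorotrimethylsilane C[Si](C)(C)Cl
Why: γ-Deprotonation of the senecioate gives the extended enolate, which is silylated on oxygen to the silyl dienolate (standard silyl ketene acetal formation).

**Step 4**
Reactants: 5 (2E)-5-{[tert-butyl(dimethyl)silyl]oxy}-3-methylpent-2-enal; 8 [(1-methoxy-3-methylbuta-1,3-dien-1-yl)oxy]trimethylsilane
Product: 9 (6S)-6-[(1E)-4-{[tert-butyl(dimethyl)silyl]oxy}-2-methylbut-1-en-1-yl]-4-methyl-5,6-dihydro-2H-pyran-2-one
Conditions: Cu(OTf)2 (10 mol %), (S)-Tol-BINAP (11 mol %), Bu4N[Ph3SiF2] (20 mol %), THF, −78 °C to rt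
Reagents that add atoms: none
Why: In this catalytic asymmetric vinylogous Mukaiyama aldol–lactonisation the copper dienolate should add through its γ-carbon to the Si face of the aldehyde under ligand control (sets C2 as S), and the aldolate closes to the six-membered lactone, whose ring enforces the Z geometry of the future C4=C5 bond.

**Step 5**
Reactants: 9 (6S)-6-[(1E)-4-{[tert-butyl(dimethyl)silyl]oxy}-2-methylbut-1-en-1-yl]-4-methyl-5,6-dihydro-2H-pyran-2-one
Product: 10 (2Z,5S,6E)-9-{[tert-butyl(dimethyl)silyl]oxy}-5-hydroxy-N-methoxy-N,3,7-trimethylnona-2,6-dienamide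
Conditions: MeNH(OMe)·HCl, Me3Al, CH2Cl2, 0 °C to rt; crude product used directly
Reagents that add atoms: N,O-dimethylhydroxylamine hydrochloride CNOC.Cl
Why: Aluminium amide aminolysis opens the temporary lactone by 1,2-attack to the Weinreb amide, leaving the Z alkene and C2 untouched.

**Step 6**
Reactants: 10 (2Z,5S,6E)-9-{[tert-butyl(dimethyl)silyl]oxy}-5-hydroxy-N-methoxy-N,3,7-trimethylnona-2,6-dienamide
Product: 11 (2Z,5S,6E)-9-{[tert-butyl(dimethyl)silyl]oxy}-N-methoxy-N,3,7-trimethyl-5-[(triisopropylsilyl)oxy]nona-2,6-dienamide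
Conditions: iPr3SiOTf, 2,6-lutidine, CH2Cl2, −78 to 0 °C
Reagents that add atoms: triisopropylsilyl trifluoromethanesulfonate CC(C)[Si](C(C)C)(C(C)C)OS(=O)(=O)C(F)(F)F
Why: Silylation of the secondary allylic alcohol prevents relactonisation and gives a group that outlasts the later cleavage of the primary silyl ether.

**Step 7**
Reactants: 11 (2Z,5S,6E)-9-{[tert-butyl(dimethyl)silyl]oxy}-N-methoxy-N,3,7-trimethyl-5-[(triisopropylsilyl)oxy]nona-2,6-dienamide
Product: 12 (2Z,5S,6E)-9-{[tert-butyl(dimethyl)silyl]oxy}-3,7-dimethyl-5-[(triisopropylsilyl)oxy]nona-2,6-dienal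
Conditions: iBu2AlH, THF, −78 °C; Rochelle salt work-up; used at once
Reagents that add atoms: none
Why: The chelated tetrahedral intermediate of the Weinreb amide collapses only on work-up, so the Z enal should form without over-reduction or isomerisation.

**Step 8**
Reactants: 12 (2Z,5S,6E)-9-{[tert-butyl(dimethyl)silyl]oxy}-3,7-dimethyl-5-[(triisopropylsilyl)oxy]nona-2,6-dienal; 13 1-methoxy-4-[(prop-2-yn-1-yloxy)methyl]benzene
Product: 15 (4R,5Z,8S,9E)-12-{[tert-butyl(dimethyl)silyl]oxy}-1-[(4-methoxybenzyl)oxy]-6,10-dimethyl-8-[(triisopropylsilyl)oxy]dodeca-5,9-dien-2-yn-4-ol, via methylzinc acetylide 14 (not isolated)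
Conditions: 13 (3 equiv), Me2Zn (3 equiv), (S,S)-ProPhenol (20 mol %), Ph3PO (40 mol %), toluene, 0 °C
Reagents that add atoms: none
Why: The dinuclear zinc–ProPhenol-catalysed alkynylation of enals should deliver the acetylide to the Si face of the aldehyde under catalyst control (sets C6, here C4, as R), independently of the remote C2 centre.

**Step 9**
Reactants: 15 (4R,5Z,8S,9E)-12-{[tert-butyl(dimethyl)silyl]oxy}-1-[(4-methoxybenzyl)oxy]-6,10-dimethyl-8-[(triisopropylsilyl)oxy]dodeca-5,9-dien-2-yn-4-ol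
Product: 17 (2Z,4R,5Z,8S,9E)-12-{[tert-butyl(dimethyl)silyl]oxy}-2-iodo-1-[(4-methoxybenzyl)oxy]-6,10-dimethyl-8-[(triisopropylsilyl)oxy]dodeca-2,5,9-trien-4-ol, via cyclic alkenylalanate 16 (not isolated)
Conditions: NaAlH2(OCH2CH2OMe)2, THF, 0 °C; then I2, −78 °C
Reagents that add atoms: iodine II
Why: Hydroxyl-directed trans-hydroalumination of the propargylic alcohol places hydrogen on C7 and aluminium on C11, and iodinolysis with retention gives the Z iodoalkene with iodine cis to the carbinol.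

**Step 10**
Reactants: 17 (2Z,4R,5Z,8S,9E)-12-{[tert-butyl(dimethyl)silyl]oxy}-2-iodo-1-[(4-methoxybenzyl)oxy]-6,10-dimethyl-8-[(triisopropylsilyl)oxy]dodeca-2,5,9-trien-4-ol
Product: 18 (5R)-5-[(1Z,4S,5E)-8-{[tert-butyl(dimethyl)silyl]oxy}-2,6-dimethyl-4-[(triisopropylsilyl)oxy]octa-1,5-dien-1-yl]-3-{[(4-methoxybenzyl)oxy]methyl}furan-2(5H)-one
Conditions: PdCl2(PPh3)2 (5 mol %), CO (1 atm), iPr2NEt, THF, 40 °C
Reagents that add atoms: carbon monoxide [C-]#[O+]
Why: Oxidative addition to zerovalent palladium, CO insertion and capture of the acylpalladium by the cis γ-hydroxyl (carbonylative lactonisation) should close ring B as the butenolide without touching C6.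

**Step 11**
Reactants: 18 (5R)-5-[(1Z,4S,5E)-8-{[tert-butyl(dimethyl)silyl]oxy}-2,6-dimethyl-4-[(triisopropylsilyl)oxy]octa-1,5-dien-1-yl]-3-{[(4-methoxybenzyl)oxy]methyl}furan-2(5H)-one
Product: 19 (5R)-5-[(1Z,4S,5E)-8-{[tert-butyl(dimethyl)silyl]oxy}-2,6-dimethyl-4-[(triisopropylsilyl)oxy]octa-1,5-dien-1-yl]-3-(hydroxymethyl)furan-2(5H)-one
Conditions: DDQ, CH2Cl2/pH 7 buffer, 0 °C
Reagents that add atoms: none
Why: Oxidative cleavage of the 4-methoxybenzyl ether frees the primary allylic alcohol under neutral conditions that spare both silyl ethers and the base-sensitive 5-alkenylbutenolide.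

**Step 12**
Reactants: 19 (5R)-5-[(1Z,4S,5E)-8-{[tert-butyl(dimethyl)silyl]oxy}-2,6-dimethyl-4-[(triisopropylsilyl)oxy]octa-1,5-dien-1-yl]-3-(hydroxymethyl)furan-2(5H)-one
Product: 20 (5R)-3-(bromomethyl)-5-[(1Z,4S,5E)-8-{[tert-butyl(dimethyl)silyl]oxy}-2,6-dimethyl-4-[(triisopropylsilyl)oxy]octa-1,5-dien-1-yl]furan-2(5H)-one
Conditions: CBr4, PPh3, CH2Cl2, −20 °C
Reagents that add atoms: carbon tetrabromide BrC(Br)(Br)Br
Why: Appel bromination converts the primary allylic alcohol to the bromide through the alkoxyphosphonium salt under neutral conditions.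

**Step 13**
Reactants: 20 (5R)-3-(bromomethyl)-5-[(1Z,4S,5E)-8-{[tert-butyl(dimethyl)silyl]oxy}-2,6-dimethyl-4-[(triisopropylsilyl)oxy]octa-1,5-dien-1-yl]furan-2(5H)-one
Product: 21 (5R)-3-(bromomethyl)-5-[(1Z,4S,5E)-8-hydroxy-2,6-dimethyl-4-[(triisopropylsilyl)oxy]octa-1,5-dien-1-yl]furan-2(5H)-one
Conditions: aq. HF (48 %), MeCN, 0 °C
Reagents that add atoms: none
Why: The primary tert-butyldimethylsilyl ether is cleaved much faster than the hindered secondary triisopropylsilyl ether, and the acrylate-type allylic bromide tolerates the nucleophile-free acidic medium.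

**Step 14**
Reactants: 21 (5R)-3-(bromomethyl)-5-[(1Z,4S,5E)-8-hydroxy-2,6-dimethyl-4-[(triisopropylsilyl)oxy]octa-1,5-dien-1-yl]furan-2(5H)-one
Product: 22 (5R)-3-(bromomethyl)-5-[(1Z,4S,5E)-2,6-dimethyl-8-oxo-4-[(triisopropylsilyl)oxy]octa-1,5-dien-1-yl]furan-2(5H)-one
Conditions: Dess–Martin periodinane, NaHCO3, CH2Cl2, 0 °C; used at once
Reagents that add atoms: none
Why: Buffered Dess–Martin oxidation gives the β,γ-unsaturated aldehyde without base, so migration of the C1=C10 bond into conjugation should be avoided.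

**Step 15**
Reactants: 22 (5R)-3-(bromomethyl)-5-[(1Z,4S,5E)-2,6-dimethyl-8-oxo-4-[(triisopropylsilyl)oxy]octa-1,5-dien-1-yl]furan-2(5H)-one
Product: 24 (2S,6R,7R,8S)-8-hydroxy-2-[(triisopropylsilyl)oxy]germacra-1(10)E,4Z,11(13)-trien-12,6-olide (2α-silyloxy, 8α-hydroxy, 6α,12-olide, H-7α), via allylchromium dichloride 23 (not isolated)
Conditions: CrCl2 (10 equiv), THF/DMF, 25 °C, slow addition of 22 over 12 h (final 2 mM)
Reagents that add atoms: none
Why: Proposed new method: two equivalents of CrCl2 convert the allylic bromide into a σ-allyl species of trivalent chromium whose CH2–Cr terminus (C13) is held trans to C6 by ring B; it adds through its γ-carbon C7 to the tethered aldehyde in a six-membered Zimmerman–Traxler transition state, so the C7=C11 bond moves to C11=C13 as the C7–C8 bond forms. The closest known reactions are the intermolecular chromium- and zinc-mediated allylations of aldehydes with 3-(bromomethyl)furan-2(5H)-ones and the intramolecular Nozaki–Hiyama–Kishi allylations of ω-formyl 2-(bromomethyl)enoates that close ten-membered germacranolide rings; their union on a butenolide is untested. Ring A is closed in a 10-exo-trig addition to the carbonyl group (SE2′ at the allyl unit), while ring B stays intact and, because C12 is already bound to O6, the new C8 alkoxide cannot form the competing 8,12-lactone. C7 is set by C6: bond formation anti to the C5 substituent gives the trans ring fusion (7R), since the cis-fused transition state would eclipse C5 and C8 on the planar lactone and the trans-fused one resembles the low-energy conformer of 6α,12-germacranolides. C8 is set by the chair transition state, in which the fixed E-type allyl geometry and an equatorial C9 give the 7,8-anti relationship (8S). The step needs ring closure over oligomerisation (high dilution, slow addition), γ- over α-attack (inherent to allylchromium reagents) and survival of the β,γ-unsaturated aldehyde and the base-sensitive butenolide (neutral, non-basic medium).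

**Step 16**
Reactants: 24 (2S,6R,7R,8S)-8-hydroxy-2-[(triisopropylsilyl)oxy]germacra-1(10)E,4Z,11(13)-trien-12,6-olide; 25 angelic acid, (2Z)-2-methylbut-2-enoic acid
Product: 27 (2S,6R,7R,8S)-8-(angeloyloxy)-2-[(triisopropylsilyl)oxy]germacra-1(10)E,4Z,11(13)-trien-12,6-olide, via angelic 2,4,6-trichlorobenzoic anhydride 26 (not isolated)
Conditions: 25, 2,4,6-Cl3C6H2COCl, Et3N, toluene, rt; then 24, 80 °C (no DMAP)
Reagents that add atoms: none
Why: Yamaguchi-type acylation through the mixed anhydride without a nucleophilic catalyst is the established way to attach an angelate without Z to E isomerisation to the tiglate, and it leaves C8 untouched.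

**Step 17**
Reactants: 27 (2S,6R,7R,8S)-8-(angeloyloxy)-2-[(triisopropylsilyl)oxy]germacra-1(10)E,4Z,11(13)-trien-12,6-olide
Product: 28 (2S,6R,7R,8S)-8-(angeloyloxy)-2-hydroxygermacra-1(10)E,4Z,11(13)-trien-12,6-olide
Conditions: Bu4NF, AcOH (1:1), THF, 0 °C to rt
Reagents that add atoms: none
Why: Buffered fluoride removes the silyl ether without acid (which would trigger transannular cyclisation of the germacra-1(10),4-diene) and without free base that could add to the methylene lactone.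

**Step 18**
Reactants: 28 (2S,6R,7R,8S)-8-(angeloyloxy)-2-hydroxygermacra-1(10)E,4Z,11(13)-trien-12,6-olide
Product: 29 (1R,2S,6R,7R,8S,10R)-8-(angeloyloxy)-1,10-epoxy-2-hydroxygermacra-4Z,11(13)-dien-12,6-olide (1β,10α-epoxide)
Conditions: mCPBA (1.05 equiv), NaHCO3, CH2Cl2, −20 °C
Reagents that add atoms: 3-chloroperoxybenzoic acid OOC(=O)c1cccc(Cl)c1
Why: In this Henbest-type directed Prilezhaev epoxidation the peracid should attack the C1=C10 bond (allylic hydroxyl, hydrogen-bond delivery) in preference to C4=C5 (deactivated by the allylic lactone oxygen), from the ring periphery in the conformer with H-2 in the alkene plane next to C14 (least allylic 1,3-strain), which gives the threo epoxy alcohol and sets C1 and C10.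

**Step 19**
Reactants: 29 (1R,2S,6R,7R,8S,10R)-8-(angeloyloxy)-1,10-epoxy-2-hydroxygermacra-4Z,11(13)-dien-12,6-olide
Product: 30 (1R,2S,4R,5S,6S,7R,8S,10R)-8-(angeloyloxy)-1,10:4,5-diepoxy-2-hydroxygermacr-11(13)-en-12,6-olide (1β,10α:4α,5α-diepoxide, 2α-hydroxy, 8α-angelate), the target
Conditions: VO(acac)2 (10 mol %), t-BuOOH (2 equiv), CH2Cl2, 0 °C to rt
Reagents that add atoms: tert-butyl hydroperoxide CC(C)(C)OO
Why: The vanadium alkoxide of the C2 hydroxyl should deliver the peroxide oxygen to the homoallylic Z alkene on the ring face that carries the hydroxyl (directed epoxidation of a homoallylic alcohol), setting C4 and C5 syn to O-2, while the electron-poor methylene lactone and angelate alkenes do not react.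

**Compound list**

1 | tert-butyl(but-3-yn-1-yloxy)dimethylsilane | C#CCCO[Si](C)(C)C(C)(C)C | starting material
2 | (E)-alkenyl(dimethyl)alane from 1 | C[Al](C)/C=C(\C)CCO[Si](C)(C)C(C)(C)C | intermediate
3 | tert-butyl{[(3E)-4-iodo-3-methylbut-3-en-1-yl]oxy}dimethylsilane | I/C=C(\C)CCO[Si](C)(C)C(C)(C)C | intermediate
4 | (E)-alkenyllithium from 3 | [Li]/C=C(\C)CCO[Si](C)(C)C(C)(C)C | intermediate
5 | (2E)-5-{[tert-butyl(dimethyl)silyl]oxy}-3-methylpent-2-enal | O=C/C=C(\C)CCO[Si](C)(C)C(C)(C)C | intermediate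
6 | methyl 3-methylbut-2-enoate | COC(=O)C=C(C)C | starting material
7 | lithium dienolate of 6 | COC(O[Li])=CC(C)=C | intermediate
8 | [(1-methoxy-3-methylbuta-1,3-dien-1-yl)oxy]trimethylsilane | COC(O[Si](C)(C)C)=CC(C)=C | intermediate
9 | (6S)-6-[(1E)-4-{[tert-butyl(dimethyl)silyl]oxy}-2-methylbut-1-en-1-yl]-4-methyl-5,6-dihydro-2H-pyran-2-one | O=C1C=C(C)C[C@@H](/C=C(\C)CCO[Si](C)(C)C(C)(C)C)O1 | intermediate
10 | (2Z,5S,6E)-9-{[tert-butyl(dimethyl)silyl]oxy}-5-hydroxy-N-methoxy-N,3,7-trimethylnona-2,6-dienamide | CON(C)C(=O)/C=C(C)\C[C@H](O)/C=C(\C)CCO[Si](C)(C)C(C)(C)C | intermediate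
11 | (2Z,5S,6E)-9-{[tert-butyl(dimethyl)silyl]oxy}-N-methoxy-N,3,7-trimethyl-5-[(triisopropylsilyl)oxy]nona-2,6-dienamide | CON(C)C(=O)/C=C(C)\C[C@H](O[Si](C(C)C)(C(C)C)C(C)C)/C=C(\C)CCO[Si](C)(C)C(C)(C)C | intermediate
12 | (2Z,5S,6E)-9-{[tert-butyl(dimethyl)silyl]oxy}-3,7-dimethyl-5-[(triisopropylsilyl)oxy]nona-2,6-dienal | O=C/C=C(C)\C[C@H](O[Si](C(C)C)(C(C)C)C(C)C)/C=C(\C)CCO[Si](C)(C)C(C)(C)C | intermediate
13 | 1-methoxy-4-[(prop-2-yn-1-yloxy)methyl]benzene | C#CCOCc1ccc(OC)cc1 | starting material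
14 | methylzinc acetylide of 13 | C[Zn]C#CCOCc1ccc(OC)cc1 | intermediate
15 | (4R,5Z,8S,9E)-12-{[tert-butyl(dimethyl)silyl]oxy}-1-[(4-methoxybenzyl)oxy]-6,10-dimethyl-8-[(triisopropylsilyl)oxy]dodeca-5,9-dien-2-yn-4-ol | COc1ccc(COCC#C[C@H](O)/C=C(C)\C[C@H](O[Si](C(C)C)(C(C)C)C(C)C)/C=C(\C)CCO[Si](C)(C)C(C)(C)C)cc1 | intermediate
16 | sodium 2,2-bis(2-methoxyethoxy)-2,5-dihydro-1,2-oxaluminol-2-uide formed from 15 (Al on C11, O on C6) | COc1ccc(COCC2=C[C@@H](/C=C(C)\C[C@H](O[Si](C(C)C)(C(C)C)C(C)C)/C=C(\C)CCO[Si](C)(C)C(C)(C)C)O[Al-]2(OCCOC)OCCOC)cc1.[Na+] | intermediate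
17 | (2Z,4R,5Z,8S,9E)-12-{[tert-butyl(dimethyl)silyl]oxy}-2-iodo-1-[(4-methoxybenzyl)oxy]-6,10-dimethyl-8-[(triisopropylsilyl)oxy]dodeca-2,5,9-trien-4-ol | COc1ccc(COC/C(I)=C/[C@H](O)/C=C(C)\C[C@H](O[Si](C(C)C)(C(C)C)C(C)C)/C=C(\C)CCO[Si](C)(C)C(C)(C)C)cc1 | intermediate
18 | (5R)-5-[(1Z,4S,5E)-8-{[tert-butyl(dimethyl)silyl]oxy}-2,6-dimethyl-4-[(triisopropylsilyl)oxy]octa-1,5-dien-1-yl]-3-{[(4-methoxybenzyl)oxy]methyl}furan-2(5H)-one | COc1ccc(COCC2=C[C@@H](/C=C(C)\C[C@H](O[Si](C(C)C)(C(C)C)C(C)C)/C=C(\C)CCO[Si](C)(C)C(C)(C)C)OC2=O)cc1 | intermediate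
19 | (5R)-5-[(1Z,4S,5E)-8-{[tert-butyl(dimethyl)silyl]oxy}-2,6-dimethyl-4-[(triisopropylsilyl)oxy]octa-1,5-dien-1-yl]-3-(hydroxymethyl)furan-2(5H)-one | OCC1=C[C@@H](/C=C(C)\C[C@H](O[Si](C(C)C)(C(C)C)C(C)C)/C=C(\C)CCO[Si](C)(C)C(C)(C)C)OC1=O | intermediate
20 | (5R)-3-(bromomethyl)-5-[(1Z,4S,5E)-8-{[tert-butyl(dimethyl)silyl]oxy}-2,6-dimethyl-4-[(triisopropylsilyl)oxy]octa-1,5-dien-1-yl]furan-2(5H)-one | BrCC1=C[C@@H](/C=C(C)\C[C@H](O[Si](C(C)C)(C(C)C)C(C)C)/C=C(\C)CCO[Si](C)(C)C(C)(C)C)OC1=O | intermediate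
21 | (5R)-3-(bromomethyl)-5-[(1Z,4S,5E)-8-hydroxy-2,6-dimethyl-4-[(triisopropylsilyl)oxy]octa-1,5-dien-1-yl]furan-2(5H)-one | BrCC1=C[C@@H](/C=C(C)\C[C@H](O[Si](C(C)C)(C(C)C)C(C)C)/C=C(\C)CCO)OC1=O | intermediate
22 | (5R)-3-(bromomethyl)-5-[(1Z,4S,5E)-2,6-dimethyl-8-oxo-4-[(triisopropylsilyl)oxy]octa-1,5-dien-1-yl]furan-2(5H)-one | BrCC1=C[C@@H](/C=C(C)\C[C@H](O[Si](C(C)C)(C(C)C)C(C)C)/C=C(\C)CC=O)OC1=O | intermediate
23 | allylchromium dichloride from 22 (CrCl2 on C13) | Cl[Cr](Cl)CC1=C[C@@H](/C=C(C)\C[C@H](O[Si](C(C)C)(C(C)C)C(C)C)/C=C(\C)CC=O)OC1=O | intermediate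
24 | (2S,6R,7R,8S)-8-hydroxy-2-[(triisopropylsilyl)oxy]germacra-1(10)E,4Z,11(13)-trien-12,6-olide | [C@H]1(O)C/C(C)=C/[C@@H](O[Si](C(C)C)(C(C)C)C(C)C)C/C(C)=C\[C@H]2OC(=O)C(=C)[C@H]12 | intermediate
25 | angelic acid, (2Z)-2-methylbut-2-enoic acid | C/C=C(/C)C(=O)O | starting material
26 | angelic 2,4,6-trichlorobenzoic anhydride | C/C=C(/C)C(=O)OC(=O)c1c(Cl)cc(Cl)cc1Cl | intermediate
27 | (2S,6R,7R,8S)-8-(angeloyloxy)-2-[(triisopropylsilyl)oxy]germacra-1(10)E,4Z,11(13)-trien-12,6-olide | [C@H]1(OC(=O)/C(C)=C\C)C/C(C)=C/[C@@H](O[Si](C(C)C)(C(C)C)C(C)C)C/C(C)=C\[C@H]2OC(=O)C(=C)[C@H]12 | intermediate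
28 | (2S,6R,7R,8S)-8-(angeloyloxy)-2-hydroxygermacra-1(10)E,4Z,11(13)-trien-12,6-olide | [C@H]1(OC(=O)/C(C)=C\C)C/C(C)=C/[C@@H](O)C/C(C)=C\[C@H]2OC(=O)C(=C)[C@H]12 | intermediate
29 | (1R,2S,6R,7R,8S,10R)-8-(angeloyloxy)-1,10-epoxy-2-hydroxygermacra-4Z,11(13)-dien-12,6-olide | [C@H]1(OC(=O)/C(C)=C\C)C[C@@]3(C)O[C@@H]3[C@@H](O)C/C(C)=C\[C@H]2OC(=O)C(=C)[C@H]12 | intermediate
30 | (1R,2S,4R,5S,6S,7R,8S,10R)-8-(angeloyloxy)-1,10:4,5-diepoxy-2-hydroxygermacr-11(13)-en-12,6-olide | C=C1C(=O)O[C@H]2[C@H]1[C@@H](OC(=O)/C(C)=C\C)C[C@@]1(C)O[C@@H]1[C@@H](O)C[C@@]1(C)O[C@@H]21 | target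

**Step count**

Total: 19 steps. Longest linear sequence: 18 steps (steps 1, 2 and 4–19, from 1).

**Steps most likely to fail**

Step 15 (proposed new method). The ring closure may lose to intermolecular allylation (oligomers) or to simple reduction of the allylic bromide, and the facial selectivity at C7 or C8 may be poor because the tether, not a free substituent, decides the approach.

Step 19. Oxygen delivery by the C2 hydroxyl may lose to attack on the other, more exposed face of the Z alkene, or the Lewis-acidic vanadium may trigger transannular opening of the 1,10-epoxide. The fallback inverts the facial sense through a bromohydrin with the hydroxyl masked; it sets out from 27 and rejoins at 30. mCPBA (NaHCO3, CH2Cl2) epoxidises the C1=C10 bond of 27 from the periphery to the 1β,10α-epoxide silyl ether F1. NBS in aqueous DME puts bromine on the face that a direct oxidant prefers and water on C4 from the opposite face, giving the 5-bromo-4-hydroxy compound F2. Ag2O closes the oxirane with inversion at C5 to the 4α,5α-epoxide silyl ether F3, and Bu4NF/AcOH gives 30.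

Step 4. The β,β-disubstituted enal may react slowly and with modest enantioselectivity, and part of the aldol product may stay as the open E ester that cannot lactonise. The fallback builds the same lactone by allylation and ring-closing metathesis; it sets out from 5 and rejoins at 9. Asymmetric methallylation of 5 with (−)-B-methallyldiisopinocampheylborane (Et2O, −78 °C; oxidative work-up) gives the homoallylic alcohol F4. Acryloyl chloride/Et3N gives the acrylate F5. Ring-closing metathesis with second-generation Grubbs catalyst (CH2Cl2, 40 °C) joins the acrylate and the 1,1-disubstituted alkene to the 4-methyl-5,6-dihydropyran-2-one 9.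

**Further compounds**

F1 | step 19 | (1R,2S,6R,7R,8S,10R)-8-(angeloyloxy)-1,10-epoxy-2-[(triisopropylsilyl)oxy]germacra-4Z,11(13)-dien-12,6-olide | [C@H]1(OC(=O)/C(C)=C\C)C[C@@]3(C)O[C@@H]3[C@@H](O[Si](C(C)C)(C(C)C)C(C)C)C/C(C)=C\[C@H]2OC(=O)C(=C)[C@H]12
F2 | step 19 | (1R,2S,4R,5R,6S,7R,8S,10R)-8-(angeloyloxy)-5-bromo-1,10-epoxy-4-hydroxy-2-[(triisopropylsilyl)oxy]germacr-11(13)-en-12,6-olide | [C@H]1(OC(=O)/C(C)=C\C)C[C@@]3(C)O[C@@H]3[C@@H](O[Si](C(C)C)(C(C)C)C(C)C)C[C@@](C)(O)[C@H](Br)[C@H]2OC(=O)C(=C)[C@H]12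
F3 | step 19 | (1R,2S,4R,5S,6S,7R,8S,10R)-8-(angeloyloxy)-1,10:4,5-diepoxy-2-[(triisopropylsilyl)oxy]germacr-11(13)-en-12,6-olide | [C@H]1(OC(=O)/C(C)=C\C)C[C@@]3(C)O[C@@H]3[C@@H](O[Si](C(C)C)(C(C)C)C(C)C)C[C@@]4(C)O[C@H]4[C@H]2OC(=O)C(=C)[C@H]12
F4 | step 4 | (4S,5E)-8-{[tert-butyl(dimethyl)silyl]oxy}-2,6-dimethylocta-1,5-dien-4-ol | C=C(C)C[C@H](O)/C=C(\C)CCO[Si](C)(C)C(C)(C)C
F5 | step 4 | (4S,5E)-8-{[tert-butyl(dimethyl)silyl]oxy}-2,6-dimethylocta-1,5-dien-4-yl prop-2-enoate | C=C(C)C[C@H](OC(=O)C=C)/C=C(\C)CCO[Si](C)(C)C(C)(C)C
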